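**Analysis of the target**

The target 12 is an open assembly of three benzene rings with no stereocentre and no ring fusion. Its central ring A carries OMe at C1, OH at C3, a 4-hydroxybenzyl group (ring C, joined through one CH2) at C4 and a 2-(2-hydroxyphenyl)ethyl group (ring D, joined through CH2CH2) at C5, while C2 and C6 bear hydrogen. The difficulty is regiochemical: C3, C4 and C5 form a contiguous oxygen–carbon–carbon triad, C4 is flanked on both sides, and C5 lies meta to both ring A oxygens, out of reach of electrophilic substitution. The two ring A oxygens must also end up differentiated, one as a methyl ether and one as a free phenol. Three free phenols make the compound electron-rich and air-sensitive, and the diarylmethane CH2 between two oxygenated rings is easily oxidised, so phenols and benzylic methylenes are best released together in the last step. The plan rests on reading the benzylic carbon on C4 as a carboxyl carbon, which turns ring A with C1 OMe, C3 OH and C4 COOH into the purchasable acid 1, whose oxygens are already differentiated. In 1 the only free position ortho to the carboxyl group is C5, where the two-carbon chain belongs, so the carboxyl group can direct C–H cleavage there, tie the chain into a lactone and later accept ring C as an acyl electrophile.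

**Retrosynthetic reasoning**

12 to 11. No skeletal bond is cut first. The CH2 between C4 and ring C and the chain CH2 next to ring D are taken back to ketone carbonyls, and the three phenols to benzyl ethers, which leads to the 1,5-diketone 11. Both carbonyl carbons are benzylic to oxygenated rings, so a single acidic hydrogenation can deoxygenate them and remove the benzyl groups at the same time. The forward step has to cleave these C–O bonds without reducing the rings.

11 to 7 and 9 (from 8). The bond between the C4 carbonyl carbon and ring C is cut. A carboxyl-derived carbon accepts an aryl nucleophile at this position, whereas benzylation of the crowded C4 of an intact ring A would offer no regiocontrol. The acyl partner is the enol lactone 7. One addition of the Grignard reagent 9 gives adduct 10, and its opening releases the diaryl ketone together with the second ketone as its enolate. The isocoumarin 7 therefore masks both side chains: its carbonyl becomes the C4 benzylic carbon and its enol ether carbons become the CH2CH2 bridge. Ring C is bought as the bromide 8.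

7 to 3 and 5. This is the central disconnection. The C5–C bond of ring A and the lactone O–C bond are cut together, which leads to the acid 3 and the styrene 5. Both bonds originate from the carboxyl group, and C5 is the only ortho C–H of 3. Electrophilic halogenation of ring A would go to C2 or C6, so a C–H functionalisation avoids a prefunctionalised ring A that is hard to obtain. The forward reaction must cleave C5–H under carboxylate direction, insert 5 with ring A on the terminal alkene carbon (passing through 6) and close the lactone oxidatively.

3 to 2 to 1. The phenol of 1 must be capped, because a free salicylate would chelate the catalyst and a free phenol would later quench 9. Benzyl is chosen because it leaves in the final hydrogenation. Exhaustive benzylation gives 2, and hydrolysis of the ester alone gives 3.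

5 to 4. The vinyl C=C is cut by a Wittig methylenation of the purchasable aldehyde 4, which already carries the benzyl-protected ring D phenol.

**Alternatives that were turned down**

Alternative 1: Ring A is built by a (2+2+2) cycloaddition that makes C1–C6, C2–C3 and C4–C5. The ether-tethered diyne benzyl{3-[4-(benzyloxy)phenyl]-3-({1-[2-(benzyloxy)phenyl]but-3-yn-1-yl}oxy)prop-1-yn-1-yl}dimethylsilane A2 and methoxyacetylene A3 would be joined under Cp*RuCl(cod) to the isochroman benzyl{1-[4-(benzyloxy)phenyl]-3-[2-(benzyloxy)phenyl]-6-methoxyisochroman-8-yl}dimethylsilane A1. In A1 the silyl group is a surrogate for the C3 phenol, and the isochroman oxygen would later be removed by benzylic hydrogenolysis.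
- For: the step is convergent, redox-neutral and atom-economic, and it places all four ring A substituents at once. The usual meta preference of such cycloadditions points the right way for A1. It also avoids exposing an electron-rich benzoic acid to hot oxidising conditions, and on that point it is stronger than the chosen route.
- Against: ring A is a simple resorcinol pattern that can be bought. The diyne A2 is an unsymmetrical ether between two secondary carbinol carbons, needs several steps and carries two stereocentres that are later destroyed. The alkyne A3 is volatile and labile. A six-atom-ring tether and a silyl-capped alkyne both slow the cycloaddition. The hindered aryl–silicon bond of A1 must then be oxidised (Tamao–Fleming) before the hydrogenolysis.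
- Comparison: the sequence through A1 would be roughly twice as long. The chosen route offers a purchased ring A with the oxygen pattern fixed and a single possible site of C–H cleavage.

Alternative 2: Ring A is formed by a polyketide-type fold that makes C3–C4 and C4–C5. The lithium enolate of 1-[4-(benzyloxy)phenyl]ethan-1-one A7 would attack the lactone carbonyl of 6-{2-[2-(benzyloxy)phenyl]ethyl}-4-methoxy-2H-pyran-2-one A5. The opened chain would then close by aldol condensation to [4-(benzyloxy)phenyl](2-{2-[2-(benzyloxy)phenyl]ethyl}-6-hydroxy-4-methoxyphenyl)methanone A4.
- For: the pyranone A5 should come in one step from purchasable 4-methoxy-6-methyl-2H-pyran-2-one A6, by deprotonation of its ring methyl group and alkylation with 1-(benzyloxy)-2-(bromomethyl)benzene A8. The ketone A4 has the C3 hydroxyl free and the C1 methyl ether in place without any protecting group on ring A, and one hydrogenation would finish the synthesis. On step count and on oxygen differentiation this is stronger than the chosen route.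
- Against: the enolate of A7 has three electrophilic positions of A5 to choose from, and it can instead remove the acidic side-chain proton next to the pyranone ring. The opened polycarbonyl chain can close through oxygen back to a pyranone as well as through carbon. The required aldol places the bulky aroyl carbon of A4 between two substituents. The alkylation of A6 with A8 must also compete with deprotonation at the ring position next to the lactone carbonyl.
- Comparison: the chosen route is longer, but each bond-forming step is a known reaction type on its substrate class, and site selectivity is fixed by the substrate and not by a competition within A5.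

Alternative 3: Ring A is closed by a (5+1) carbonylation in which carbon monoxide A11 becomes C1, making C1–C2 and C1–C6. The tertiary propargylic ester 3-[4-(benzyloxy)benzyl]-6-[2-(benzyloxy)phenyl]-4-methylidenehex-1-yn-3-yl 2,2-dimethylpropanoate A10 would undergo a 1,2-acyloxy shift and carbonylative closure under [Rh(CO)2Cl]2 to 2-[4-(benzyloxy)benzyl]-3-{2-[2-(benzyloxy)phenyl]ethyl}-5-hydroxyphenyl pivalate A9.
- For: in A9 the two ring A oxygens emerge differentiated (free hydroxyl at C1 for methylation, ester at C3), and both side chains are already at their final oxidation level. No benzylic deoxygenation is needed, which is an advantage over the chosen endgame.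
- Against: the enyne A10 needs a long preparation that ends with acylation of a hindered tertiary alcohol. Its tertiary ester can ionise or eliminate. Closure to a five-membered ketone (Rautenstrauch-type) competes with uptake of A11. Pressurised A11 and [Rh(CO)2Cl]2 are required. Methylation, ester removal and debenzylation of A9 still follow.
- Comparison: the count through A10 and A9 is clearly higher than six steps. The chosen route offers a purchased ring A and a short, convergent sequence.

Key step: step 4

Remark on the chemistry: ring A positions are numbered as in the target throughout (C1 OMe, C3 oxygen, C4 carboxyl-derived carbon, C5 chain). Compound 11 is written as the open-chain 1,5-diketone; whether it is isolated in this form or partly as its cyclic hemiketal (the protonated form of 10) does not matter, since both are reduced to 12 in step 6.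

**Route**

Step 1
Reactants: 1 2-hydroxy-4-methoxybenzoic acid
Product: 2 benzyl 2-(benzyloxy)-4-methoxybenzoate
Conditions: BnBr (2.3 equiv), K2CO3 (3 equiv), DMF, 60 °C
Reagents that add atoms: benzyl bromide, BrCc1ccccc1
Why: Williamson ether synthesis combined with carboxylate O-alkylation (both SN2 on a benzylic bromide); K2CO3 in DMF deprotonates the acid and the hydrogen-bonded phenol, and excess benzyl bromide with gentle heating should complete the slower phenol alkylation.

Step 2
Reactants: 2 benzyl 2-(benzyloxy)-4-methoxybenzoate
Product: 3 2-(benzyloxy)-4-methoxybenzoic acid
Conditions: LiOH·H2O, THF/H2O, 60 °C; then 1 M HCl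
Reagents that add atoms: lithium hydroxide, [Li+].[OH-]
Why: Saponification (acyl–oxygen cleavage by hydroxide) removes only the ester benzyl group, since the aryl benzyl ether and the methyl ether are inert to aqueous base; acidification releases the free acid needed as directing group.

Step 3
Reactants: 4 2-(benzyloxy)benzaldehyde
Product: 5 1-(benzyloxy)-2-vinylbenzene
Conditions: MePPh3Br, KOtBu, THF, 0 °C to rt
Reagents that add atoms: methyltriphenylphosphonium bromide, C[P+](c1ccccc1)(c1ccccc1)c1ccccc1.[Br-]
Why: Wittig methylenation with the non-stabilised ylide formed from the phosphonium salt and KOtBu; the aldehyde has no α-hydrogen, so enolisation cannot compete, and the benzyl ether is untouched.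

Step 4
Reactants: 3 2-(benzyloxy)-4-methoxybenzoic acid; 5 1-(benzyloxy)-2-vinylbenzene
Product: 7 8-(benzyloxy)-3-[2-(benzyloxy)phenyl]-6-methoxy-1H-isochromen-1-one, via E-stilbene-2-carboxylic acid 6 (not isolated)
Conditions: Pd(OAc)2 (10 mol%), Ag2O (2.2 equiv), DMF, 110 °C
Reagents that add atoms: none
Why: The closest known reaction type is the carboxylate-directed ortho C–H olefination of benzoic acids with styrenes, followed by oxidative Wacker-type lactonisation to 3-arylisocoumarins, under Pd(OAc)2 with a silver oxidant; it is applied here to a new pair of partners. The carboxylate of 3 binds divalent palladium, and acetate-assisted concerted metalation–deprotonation gives a five-membered palladacycle at C5. Styrene 5 inserts into the aryl–palladium bond with ring A on the unsubstituted alkene carbon, and β-hydride elimination gives the stilbene acid 6; the zerovalent palladium is reoxidised by Ag2O. In a second cycle divalent palladium activates the alkene of 6, the carboxylate oxygen attacks the carbon bearing the 2-benzyloxyphenyl group, and β-hydride elimination from that carbon forms the enol lactone double bond, with a second reoxidation by Ag2O. The pyranone ring is thus closed by 6-endo-trig oxypalladation, favoured because the attacked carbon is benzylic to an electron-rich ortho-alkoxyaryl ring. No stereocentre is formed, and the alkene geometry of 6 is of no consequence once the ring is closed. The step needs site selectivity, which the substrate secures because C5 is the only free position ortho to the carboxylate (the other is blocked by the benzyloxy group), and terminal insertion of the styrene, which is the normal polarity for vinylarenes. Should 5-exo closure compete, the isomeric five-membered enol lactone would lead to the same carbon skeleton after steps 5 and 6.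

Step 5
Reactants: 7 8-(benzyloxy)-3-[2-(benzyloxy)phenyl]-6-methoxy-1H-isochromen-1-one; 8 1-(benzyloxy)-4-bromobenzene
Product: 11 1-[2-(benzyloxy)phenyl]-2-{3-(benzyloxy)-2-[4-(benzyloxy)benzoyl]-5-methoxyphenyl}ethan-1-one, via [4-(benzyloxy)phenyl]magnesium bromide 9 (not isolated), via bromomagnesium lactolate adduct 10 (not isolated)
Conditions: 8, Mg, THF, rt to 50 °C; then 7, THF, −78 to 0 °C; sat. aq. NH4Cl
Reagents that add atoms: none
Why: Grignard formation and 1,2-addition to the carbonyl of an enol lactone; adduct 10 either persists as the cyclic magnesium lactolate or opens by expelling the enol oxygen, which unveils the diaryl ketone together with the second ketone as its magnesium enolate. In either form the new carbonyl is masked or deactivated (the enolate is conjugated through ring A with the doubly ortho-substituted ketone), so a second addition should be slow, and protonation on work-up gives 11.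

Step 6
Reactants: 11 1-[2-(benzyloxy)phenyl]-2-{3-(benzyloxy)-2-[4-(benzyloxy)benzoyl]-5-methoxyphenyl}ethan-1-one
Product: 12 2-(4-hydroxybenzyl)-3-[2-(2-hydroxyphenyl)ethyl]-5-methoxyphenol
Conditions: H2 (3 bar), Pd/C (10% palladium on carbon), AcOH/EtOAc, cat. HClO4, rt
Reagents that add atoms: none
Why: Catalytic hydrogenation with benzylic hydrogenolysis under acid; each aryl ketone passes through a benzylic alcohol (or, after acid-induced ring closure, a cyclic benzylic ether or oxocarbenium ion), and every such C–O bond lies next to an oxygen-substituted ring and should be cleaved to CH2 on Pd/C. The three O-benzyl ethers are hydrogenolysed in the same operation, and at room temperature and low pressure the arene rings should remain unreduced.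

**Compound list**

1 | 2-hydroxy-4-methoxybenzoic acid | COc1ccc(C(=O)O)c(O)c1 | starting material
2 | benzyl 2-(benzyloxy)-4-methoxybenzoate | COc1ccc(C(=O)OCc2ccccc2)c(OCc2ccccc2)c1 | intermediate
3 | 2-(benzyloxy)-4-methoxybenzoic acid | COc1ccc(C(=O)O)c(OCc2ccccc2)c1 | intermediate
4 | 2-(benzyloxy)benzaldehyde | O=Cc1ccccc1OCc1ccccc1 | starting material
5 | 1-(benzyloxy)-2-vinylbenzene | C=Cc1ccccc1OCc1ccccc1 | intermediate
6 | (E)-2-(benzyloxy)-6-{2-[2-(benzyloxy)phenyl]ethenyl}-4-methoxybenzoic acid (not isolated) | COc1cc(OCc2ccccc2)c(C(=O)O)c(/C=C/c2ccccc2OCc2ccccc2)c1 | intermediate
7 | 8-(benzyloxy)-3-[2-(benzyloxy)phenyl]-6-methoxy-1H-isochromen-1-one | COc1cc(OCc2ccccc2)c2c(c1)C=C(c1ccccc1OCc1ccccc1)OC2=O | intermediate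
8 | 1-(benzyloxy)-4-bromobenzene | Brc1ccc(OCc2ccccc2)cc1 | starting material
9 | [4-(benzyloxy)phenyl]magnesium bromide (not isolated) | Br[Mg]c1ccc(OCc2ccccc2)cc1 | intermediate
10 | bromomagnesium 8-(benzyloxy)-1-[4-(benzyloxy)phenyl]-3-[2-(benzyloxy)phenyl]-6-methoxy-1H-isochromen-1-olate, racemic (not isolated) | COc1cc(OCc2ccccc2)c2c(c1)C=C(c1ccccc1OCc1ccccc1)OC2(O[Mg]Br)c1ccc(OCc2ccccc2)cc1 | intermediate
11 | 1-[2-(benzyloxy)phenyl]-2-{3-(benzyloxy)-2-[4-(benzyloxy)benzoyl]-5-methoxyphenyl}ethan-1-one | COc1cc(OCc2ccccc2)c(C(=O)c2ccc(OCc3ccccc3)cc2)c(CC(=O)c2ccccc2OCc2ccccc2)c1 | intermediate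
12 | 2-(4-hydroxybenzyl)-3-[2-(2-hydroxyphenyl)ethyl]-5-methoxyphenol | COc1cc(O)c(Cc2ccc(O)cc2)c(CCc2ccccc2O)c1 | target

**Step count and risk**

Total step count: 6. Longest linear sequence: 5 steps (steps 1, 2, 4, 5 and 6 from compound 1); step 3 is a one-step side branch that joins at step 4.

Least certain steps:

Step 4 (key step). The most likely failure is loss of carbon dioxide from the acid before C–H cleavage. Ortho-alkoxybenzoic acids are among the substrates most prone to protodecarboxylation or decarboxylative coupling at C4 under hot Pd(OAc)2/Ag2O conditions. Further risks are slow metalation at C5, which is meta to both oxygens and therefore not electron-rich, undirected palladation at the electron-rich C2 or C6 positions, and oligomerisation of the styrene. Partial 5-exo closure would be harmless for the reason given in the step.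

The fallback abandons C–H activation for lateral metalation of a toluate. It sets out from the aldehyde 4 (with 9, made from the bromide 8, as second partner) and comes back to the route at 12. Purchasable methyl 2-hydroxy-4-methoxy-6-methylbenzoate F1 would be benzylated (BnBr, K2CO3, DMF) to methyl 2-(benzyloxy)-4-methoxy-6-methylbenzoate F2. Deprotonation of its ring methyl group with LiN(iPr)2 in THF at −78 °C and addition of 4 should give, after the alkoxide closes onto the ester, racemic 8-(benzyloxy)-3-[2-(benzyloxy)phenyl]-6-methoxy-3,4-dihydro-1H-isochromen-1-one F3. One equivalent of 9 at −78 °C should add once to this lactone to give 8-(benzyloxy)-1-[4-(benzyloxy)phenyl]-3-[2-(benzyloxy)phenyl]-6-methoxy-3,4-dihydro-1H-isochromen-1-ol F4 as a mixture of diastereomers. Under the conditions of step 6, F4 loses both ring C–O bonds and the benzyl groups and gives 12; its stereocentres vanish on the way. The price is a less common ring A building block and a stoichiometric strong base at low temperature.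

Step 5. The likely failures are a second aryl addition to the liberated diaryl ketone, if the lactolate or enolate protects it less than expected, and sluggish attack at the lactone carbonyl, which is hindered by the neighbouring benzyloxy group.

The fallback lowers the carbonyl to the aldehyde oxidation level, where over-addition is impossible. It sets out from 7 and comes back at 12. Reduction of 7 with iBu2AlH in CH2Cl2 at −78 °C should give racemic 8-(benzyloxy)-3-[2-(benzyloxy)phenyl]-6-methoxy-1H-isochromen-1-ol F5. With about 2.2 equivalents of 9, the first equivalent deprotonates the lactol and opens it to an aldehyde that carries the ketone as its enolate, and the second adds to the aldehyde. This should give racemic 1-[2-(benzyloxy)phenyl]-2-(3-(benzyloxy)-2-{[4-(benzyloxy)phenyl](hydroxy)methyl}-5-methoxyphenyl)ethan-1-one F6. F6 lies one oxidation level below 11 and is converted into 12 under the conditions of step 6.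

Step 6. The likely failures are incomplete deoxygenation and over-reduction. The reduction may stall at a cyclic benzylic ether or a benzylic alcohol, or at a hydrogen-bonded ortho-hydroxyaryl ketone once debenzylation has outrun carbonyl reduction. Forcing the conditions to overcome this may begin to saturate the electron-rich phenol rings.

The fallback separates deoxygenation from debenzylation. It sets out from 11 and comes back at 12. Ionic hydrogenation with Et3SiH and CF3CO2H in CH2Cl2 (0 °C to rt) should reduce both carbonyls through oxocarbenium and benzylic cations, each stabilised by an alkoxy-substituted ring, to 1-(benzyloxy)-2-[4-(benzyloxy)benzyl]-3-{2-[2-(benzyloxy)phenyl]ethyl}-5-methoxybenzene F7. Plain neutral hydrogenolysis of F7 (H2, Pd/C, EtOAc/MeOH) then removes the three benzyl groups to give 12.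

**Further compounds**

F1 | step 4 | methyl 2-hydroxy-4-methoxy-6-methylbenzoate | COC(=O)c1c(C)cc(OC)cc1O
F2 | step 4 | methyl 2-(benzyloxy)-4-methoxy-6-methylbenzoate | COC(=O)c1c(C)cc(OC)cc1OCc1ccccc1
F3 | step 4 | 8-(benzyloxy)-3-[2-(benzyloxy)phenyl]-6-methoxy-3,4-dihydro-1H-isochromen-1-one, racemic | COc1cc(OCc2ccccc2)c2c(c1)CC(c1ccccc1OCc1ccccc1)OC2=O
F4 | step 4 | 8-(benzyloxy)-1-[4-(benzyloxy)phenyl]-3-[2-(benzyloxy)phenyl]-6-methoxy-3,4-dihydro-1H-isochromen-1-ol, mixture of diastereomers | COc1cc(OCc2ccccc2)c2c(c1)CC(c1ccccc1OCc1ccccc1)OC2(O)c1ccc(OCc2ccccc2)cc1
F5 | step 5 | 8-(benzyloxy)-3-[2-(benzyloxy)phenyl]-6-methoxy-1H-isochromen-1-ol, racemic | COc1cc(OCc2ccccc2)c2c(c1)C=C(c1ccccc1OCc1ccccc1)OC2O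
F6 | step 5 | 1-[2-(benzyloxy)phenyl]-2-(3-(benzyloxy)-2-{[4-(benzyloxy)phenyl](hydroxy)methyl}-5-methoxyphenyl)ethan-1-one, racemic | COc1cc(OCc2ccccc2)c(C(O)c2ccc(OCc3ccccc3)cc2)c(CC(=O)c2ccccc2OCc2ccccc2)c1
F7 | step 6 | 1-(benzyloxy)-2-[4-(benzyloxy)benzyl]-3-{2-[2-(benzyloxy)phenyl]ethyl}-5-methoxybenzene | COc1cc(OCc2ccccc2)c(Cc2ccc(OCc3ccccc3)cc2)c(CCc2ccccc2OCc2ccccc2)c1
A1 | alternative 1 | benzyl{1-[4-(benzyloxy)phenyl]-3-[2-(benzyloxy)phenyl]-6-methoxyisochroman-8-yl}dimethylsilane, mixture of diastereomers | COc1cc([Si](C)(C)Cc2ccccc2)c2c(c1)CC(c1ccccc1OCc1ccccc1)OC2c1ccc(OCc2ccccc2)cc1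
A2 | alternative 1 | benzyl{3-[4-(benzyloxy)phenyl]-3-({1-[2-(benzyloxy)phenyl]but-3-yn-1-yl}oxy)prop-1-yn-1-yl}dimethylsilane, mixture of diastereomers | C#CCC(c1ccccc1OCc1ccccc1)OC(c1ccc(OCc2ccccc2)cc1)C#C[Si](C)(C)Cc1ccccc1
A3 | alternative 1 | methoxyacetylene | COC#C
A4 | alternative 2 | [4-(benzyloxy)phenyl](2-{2-[2-(benzyloxy)phenyl]ethyl}-6-hydroxy-4-methoxyphenyl)methanone | COc1cc(O)c(C(=O)c2ccc(OCc3ccccc3)cc2)c(CCc2ccccc2OCc2ccccc2)c1
A5 | alternative 2 | 6-{2-[2-(benzyloxy)phenyl]ethyl}-4-methoxy-2H-pyran-2-one | COC1=CC(=O)OC(CCc2ccccc2OCc2ccccc2)=C1
A6 | alternative 2 | 4-methoxy-6-methyl-2H-pyran-2-one | COC1=CC(=O)OC(C)=C1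
A7 | alternative 2 | 1-[4-(benzyloxy)phenyl]ethan-1-one | CC(=O)c1ccc(OCc2ccccc2)cc1
A8 | alternative 2 | 1-(benzyloxy)-2-(bromomethyl)benzene | BrCc1ccccc1OCc1ccccc1
A9 | alternative 3 | 2-[4-(benzyloxy)benzyl]-3-{2-[2-(benzyloxy)phenyl]ethyl}-5-hydroxyphenyl pivalate | CC(C)(C)C(=O)Oc1cc(O)cc(CCc2ccccc2OCc2ccccc2)c1Cc1ccc(OCc2ccccc2)cc1
A10 | alternative 3 | 3-[4-(benzyloxy)benzyl]-6-[2-(benzyloxy)phenyl]-4-methylidenehex-1-yn-3-yl 2,2-dimethylpropanoate, racemic | C#CC(Cc1ccc(OCc2ccccc2)cc1)(OC(=O)C(C)(C)C)C(=C)CCc1ccccc1OCc1ccccc1
A11 | alternative 3 | carbon monoxide | [C-]#[O+]
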